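**Plan**
Feature: ring A carries oxygen on alternate carbons (C3 OH, C5 OMe, C4 H between them) and carbon on C1 (ethylene bridge), C2 and C6 (benzyls). This is the pattern of a folded 3,5,7-triketo ester, and the C2 benzylic CH2 stands where the ester carbon lands.
Cuts, in order: the CH2–aryl bond of the C2 benzyl group (aldehyde + aryl Grignard), the ring A C1–C2 bond (aldol aromatization), the open-chain C6–C1 bond (dianion + Weinreb amide), the C4–C5 bond (dioxinone dienolate + acid chloride), and the ring B aryl–CH2 bond (Negishi).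
Forward: ring B and the three phenol rings are bought. Ring B is homologated and benzylated, and the chain is joined C4–C5, then C6–C1. Ring A, the only ring made, closes in step 8; ester-to-benzyl conversion and global hydrogenolysis finish the route.
Stereochemistry: the target is achiral. The centres that appear on the way (chain C6, the aldol adduct, the carbinol) are racemic and are all erased.

Key step: step 8

Assumption: ring A numbering (C1 = bridge carbon, then C2 to C6 passing through the OH-bearing C3) is also used for the open-chain precursors; Bn = benzyl; ArB = 5-(benzyloxy)-2-[4-(benzyloxy)benzyl]phenyl, the protected ring B with its benzyl group.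

**Step 1**
Reactants: 1 2-bromo-5-hydroxybenzaldehyde
Product: 2 5-(benzyloxy)-2-bromobenzaldehyde
Conditions: BnBr, K2CO3, DMF, rt
Reagents that add atoms: benzyl bromide, BrCc1ccccc1
Why: Williamson ether synthesis: K2CO3 deprotonates only the phenol, the phenoxide displaces bromide, and the aldehyde and aryl bromide are untouched.

**Step 2**
Reactants: 2 5-(benzyloxy)-2-bromobenzaldehyde; 3 Meldrum's acid (2,2-dimethyl-1,3-dioxane-4,6-dione)
Product: 6 3-[5-(benzyloxy)-2-bromophenyl]propanoic acid, via arylidene Meldrum's acid 4 (not isolated), via benzyl Meldrum's acid 5 (not isolated)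
Conditions: HCO2H/Et3N (5:2), rt, then 100 °C
Reagents that add atoms: none
Why: One-pot Knoevenagel condensation, formate transfer reduction of the strongly electrophilic alkylidene 4 and thermal ring opening with decarboxylation of 5 is an established reductive two-carbon homologation of aryl aldehydes, and with no metal catalyst present it spares the aryl bromide and the benzyl ether, which an olefination and hydrogenation sequence would endanger.

**Step 3**
Reactants: 6 3-[5-(benzyloxy)-2-bromophenyl]propanoic acid
Product: 8 3-[5-(benzyloxy)-2-bromophenyl]-N-methoxy-N-methylpropanamide, via acyl imidazole 7 (not isolated)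
Conditions: carbonyldiimidazole, CH2Cl2, rt; then MeNH(OMe)·HCl, rt
Reagents that add atoms: N,O-dimethylhydroxylamine hydrochloride, CNOC.Cl
Why: Carbonyldiimidazole activation followed by aminolysis of acyl imidazole 7 is a standard neutral Weinreb amide synthesis with which nothing else in the molecule can interfere.

**Step 4**
Reactants: 8 3-[5-(benzyloxy)-2-bromophenyl]-N-methoxy-N-methylpropanamide; 9 4-(benzyloxy)benzyl chloride
Product: 11 3-{5-(benzyloxy)-2-[4-(benzyloxy)benzyl]phenyl}-N-methoxy-N-methylpropanamide, via 4-(benzyloxy)benzylzinc chloride 10 (not isolated)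
Conditions: 9, Zn dust, LiCl, THF, 0 °C to rt; then 8, Pd(OAc)2 (2 mol %), SPhos (4 mol %), THF, rt to 50 °C
Reagents that add atoms: none
Why: Negishi sp3–sp2 cross-coupling: LiCl-assisted zinc insertion converts the benzylic chloride into 10 with little Wurtz coupling, the bulky electron-rich phosphine lets zerovalent palladium insert into the hindered, electron-rich C–Br bond, and the organozinc is too mild to attack the Weinreb amide.

**Step 5**
Reactants: 12 3-[4-(benzyloxy)phenyl]propanoic acid
Product: 13 3-[4-(benzyloxy)phenyl]propanoyl chloride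
Conditions: (COCl)2, DMF (cat.), CH2Cl2, 0 °C to rt; evaporation
Reagents that add atoms: oxalyl chloride, O=C(Cl)C(=O)Cl
Why: Vilsmeier-type activation by oxalyl chloride and catalytic DMF turns the acid into its chloride under conditions that leave the aryl benzyl ether intact, and all by-products are volatile.

**Step 6**
Reactants: 13 3-[4-(benzyloxy)phenyl]propanoyl chloride; 14 2,2,6-trimethyl-4H-1,3-dioxin-4-one
Product: 16 keto-dioxinone 6-{4-[4-(benzyloxy)phenyl]-2-oxobutyl}-2,2-dimethyl-4H-1,3-dioxin-4-one, via lithium dienolate 15 (not isolated)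
Conditions: 14 (2 equiv), LiN(SiMe3)2 (2 equiv), THF, −78 °C; then 13 (1 equiv), −78 °C; 1 M HCl
Reagents that add atoms: none
Why: Kinetic deprotonation of the 6-methyl group gives the vinylogous ester enolate 15, whose acylation by acid chlorides at the terminal carbon (C4–C5 bond) is the standard entry to keto-dioxinones, the second equivalent of 15 being there to absorb the more acidic proton of 16.

**Step 7**
Reactants: 16 keto-dioxinone; 11 ring B Weinreb amide
Product: 18 diketo-dioxinone 6-{3-[4-(benzyloxy)benzyl]-2,4-dioxo-6-ArB-hexyl}-2,2-dimethyl-4H-1,3-dioxin-4-one (racemic), via dilithium dianion 17 (not isolated)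
Conditions: 16 (1.5 equiv), LiN(iPr)2 (3.1 equiv), THF, −78 to −40 °C; then 11 (1 equiv), −78 to −10 °C; 1 M HCl
Reagents that add atoms: none
Why: Claisen-type acylation of a 1,3-dicarbonyl dianion: 17 reacts at its last-formed and most basic carbanion (future C6), the chelated tetrahedral adduct of the Weinreb amide holds until the acid quench so that neither over-addition nor proton exchange with the product occurs, and the new C6 centre is racemic, freely enolising and destined to become sp2.

**Step 8**
Reactants: 18 diketo-dioxinone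
Product: 22 methyl 5-[4-(benzyloxy)benzyl]-6-(2-ArB-ethyl)-2,4-dihydroxybenzoate, via acylketene 19 (not isolated), via triketo methyl ester 20 (not isolated), via cyclic aldol adduct 21 (not isolated)
Conditions: MeOH (excess), PhMe, 110 °C, sealed tube; then Cs2CO3, MeOH, rt; then HCl in MeOH, rt
Reagents that add atoms: methanol, CO
Why: At 110 °C 18 loses acetone by a retro-[4+2] fragmentation, and the acylketene 19 is captured by the large excess of methanol as triketo ester 20 before the C5 enol oxygen can close onto the ketene to give a 2-pyrone. Cs2CO3 then enolises the ester-flanked C2 methylene, which adds to the C1 ketone in a 6-(enolexo)-exo-trig aldol that forms the C1–C2 bond and closes ring A as 21; HCl in methanol dehydrates 21 and the C3 and C5 ketones enolise to the two phenols. The closest known reaction type is the thermolysis of diketo-dioxinones with alcohol capture followed by base-then-acid aldol aromatization to resorcylates. No stereocentre is set, since the enolising C6 centre of 18 and the three centres of 21 all end as sp2 carbons. The step needs this one folding to win: of the doubly activated carbons, C4 could reach a carbonyl only through a four-membered ring and C6 could only attack the ester to give a quaternary trione that cannot aromatise and reverts, while the singly activated bridge CH2 is not deprotonated by carbonate, so C2 onto C1 is the only path that drains irreversibly to an arene. The ester finishes on C2 hydrogen-bonded to the C3 hydroxyl, which is what tells the two phenols apart in step 9.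

**Step 9**
Reactants: 22 methyl resorcylate
Product: 23 methyl 5-[4-(benzyloxy)benzyl]-6-(2-ArB-ethyl)-2-hydroxy-4-methoxybenzoate
Conditions: MeI (1.1 equiv), K2CO3, acetone, rt
Reagents that add atoms: iodomethane, CI
Why: Selective Williamson methylation of a 2,4-dihydroxybenzoate: the C3 hydroxyl is tied up in a hydrogen bond to the ester carbonyl and is both less acidic and less nucleophilic, so one equivalent of MeI with a weak base should alkylate only the free C5 hydroxyl.

**Step 10**
Reactants: 23 C5 methyl ether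
Product: 24 methyl 2-(benzyloxy)-5-[4-(benzyloxy)benzyl]-6-(2-ArB-ethyl)-4-methoxybenzoate
Conditions: BnBr (excess), K2CO3, DMF, 60 °C
Reagents that add atoms: benzyl bromide, BrCc1ccccc1
Why: Williamson benzylation under more forcing conditions overcomes the hydrogen bond and masks the C3 hydroxyl, so that no ortho-hydroxybenzyl alcohol prone to quinone methide formation arises in step 11 and no acidic proton meets the Grignard reagent in step 13.

**Step 11**
Reactants: 24 fully protected benzoate
Product: 25 {2-(benzyloxy)-5-[4-(benzyloxy)benzyl]-6-(2-ArB-ethyl)-4-methoxyphenyl}methanol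
Conditions: LiAlH4, THF, 0 °C to rt
Reagents that add atoms: none
Why: LiAlH4 reduction of a di-ortho-substituted benzoate goes cleanly to the benzylic alcohol where partial reduction to the aldehyde would be unreliable, and aryl ethers are inert to hydride.

**Step 12**
Reactants: 25 benzylic alcohol
Product: 26 2-(benzyloxy)-5-[4-(benzyloxy)benzyl]-6-(2-ArB-ethyl)-4-methoxybenzaldehyde
Conditions: Dess–Martin periodinane, CH2Cl2, 0 °C to rt
Reagents that add atoms: none
Why: Dess–Martin oxidation converts the primary benzylic alcohol into the aldehyde at room temperature without over-oxidation and without touching the diarylmethane CH2 groups or the ethers.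

**Step 13**
Reactants: 26 ring A aldehyde; 27 4-benzyloxybromobenzene
Product: 29 [4-(benzyloxy)phenyl]{2-(benzyloxy)-5-[4-(benzyloxy)benzyl]-6-(2-ArB-ethyl)-4-methoxyphenyl}methanol (racemic), via 4-(benzyloxy)phenylmagnesium bromide 28 (not isolated)
Conditions: 27, Mg turnings, THF, reflux; then 26, THF, 0 °C to rt; aq. NH4Cl
Reagents that add atoms: none
Why: Grignard addition to an aldehyde forms the last diarylmethane C–C bond, the aldehyde being the only electrophile in 26, and the new carbinol centre is formed racemic, which is irrelevant because step 14 removes it.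

**Step 14**
Reactants: 29 diaryl carbinol
Product: 30 CNP0147493.0
Conditions: H2 (1–3 bar), 10% Pd/C, EtOAc/EtOH, AcOH (cat.), rt
Reagents that add atoms: none
Why: Catalytic hydrogenolysis: the five O-benzyl bonds and the doubly benzylic C–OH bond, which is activated by ortho and para oxygen on its flanking rings, should all be cleaved over palladium under weakly acidic conditions, while the diarylmethane C–C bonds, the methyl ether and the arenes are not reduced.

**Compound list**
1 | 2-bromo-5-hydroxybenzaldehyde | O=Cc1cc(O)ccc1Br | starting material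
2 | 5-(benzyloxy)-2-bromobenzaldehyde | O=Cc1cc(OCc2ccccc2)ccc1Br | intermediate
3 | Meldrum's acid (2,2-dimethyl-1,3-dioxane-4,6-dione) | CC1(C)OC(=O)CC(=O)O1 | starting material
4 | 5-[5-(benzyloxy)-2-bromobenzylidene]-2,2-dimethyl-1,3-dioxane-4,6-dione (not isolated) | CC1(C)OC(=O)C(=Cc2cc(OCc3ccccc3)ccc2Br)C(=O)O1 | intermediate
5 | 5-[5-(benzyloxy)-2-bromobenzyl]-2,2-dimethyl-1,3-dioxane-4,6-dione (not isolated) | CC1(C)OC(=O)C(Cc2cc(OCc3ccccc3)ccc2Br)C(=O)O1 | intermediate
6 | 3-[5-(benzyloxy)-2-bromophenyl]propanoic acid | OC(=O)CCc1cc(OCc2ccccc2)ccc1Br | intermediate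
7 | 1-{3-[5-(benzyloxy)-2-bromophenyl]propanoyl}imidazole (not isolated) | O=C(CCc1cc(OCc2ccccc2)ccc1Br)n1ccnc1 | intermediate
8 | 3-[5-(benzyloxy)-2-bromophenyl]-N-methoxy-N-methylpropanamide | CON(C)C(=O)CCc1cc(OCc2ccccc2)ccc1Br | intermediate
9 | 4-(benzyloxy)benzyl chloride | ClCc1ccc(OCc2ccccc2)cc1 | starting material
10 | 4-(benzyloxy)benzylzinc chloride, LiCl-solubilised (not isolated) | Cl[Zn]Cc1ccc(OCc2ccccc2)cc1 | intermediate
11 | 3-{5-(benzyloxy)-2-[4-(benzyloxy)benzyl]phenyl}-N-methoxy-N-methylpropanamide | CON(C)C(=O)CCc1cc(OCc2ccccc2)ccc1Cc1ccc(OCc2ccccc2)cc1 | intermediate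
12 | 3-[4-(benzyloxy)phenyl]propanoic acid | OC(=O)CCc1ccc(OCc2ccccc2)cc1 | starting material
13 | 3-[4-(benzyloxy)phenyl]propanoyl chloride | ClC(=O)CCc1ccc(OCc2ccccc2)cc1 | intermediate
14 | 2,2,6-trimethyl-4H-1,3-dioxin-4-one | CC1=CC(=O)OC(C)(C)O1 | starting material
15 | lithium dienolate of 14 (not isolated) | [Li+].C=C1C=C([O-])OC(C)(C)O1 | intermediate
16 | 6-{4-[4-(benzyloxy)phenyl]-2-oxobutyl}-2,2-dimethyl-4H-1,3-dioxin-4-one | CC1(C)OC(=O)C=C(CC(=O)CCc2ccc(OCc3ccccc3)cc2)O1 | intermediate
17 | dilithium dianion (bis-enolate) of 16 (not isolated) | [Li+].[Li+].CC1(C)OC([O-])=CC(=CC([O-])=CCc2ccc(OCc3ccccc3)cc2)O1 | intermediate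
18 | 6-{3-[4-(benzyloxy)benzyl]-6-{5-(benzyloxy)-2-[4-(benzyloxy)benzyl]phenyl}-2,4-dioxohexyl}-2,2-dimethyl-4H-1,3-dioxin-4-one (racemic, enolising centre) | CC1(C)OC(=O)C=C(CC(=O)C(Cc2ccc(OCc3ccccc3)cc2)C(=O)CCc2cc(OCc3ccccc3)ccc2Cc2ccc(OCc3ccccc3)cc2)O1 | intermediate
19 | acylketene, 6-[4-(benzyloxy)benzyl]-9-ArB-3,5,7-trioxonon-1-en-1-one (racemic, not isolated) | O=C=CC(=O)CC(=O)C(Cc1ccc(OCc2ccccc2)cc1)C(=O)CCc1cc(OCc2ccccc2)ccc1Cc1ccc(OCc2ccccc2)cc1 | intermediate
20 | methyl 6-[4-(benzyloxy)benzyl]-9-ArB-3,5,7-trioxononanoate (racemic, not isolated) | COC(=O)CC(=O)CC(=O)C(Cc1ccc(OCc2ccccc2)cc1)C(=O)CCc1cc(OCc2ccccc2)ccc1Cc1ccc(OCc2ccccc2)cc1 | intermediate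
21 | methyl 5-[4-(benzyloxy)benzyl]-6-hydroxy-2,4-dioxo-6-(2-ArB-ethyl)cyclohexanecarboxylate (mixture of stereoisomers and tautomers, not isolated) | COC(=O)C1C(=O)CC(=O)C(Cc2ccc(OCc3ccccc3)cc2)C1(O)CCc1cc(OCc2ccccc2)ccc1Cc1ccc(OCc2ccccc2)cc1 | intermediate
22 | methyl 5-[4-(benzyloxy)benzyl]-6-(2-{5-(benzyloxy)-2-[4-(benzyloxy)benzyl]phenyl}ethyl)-2,4-dihydroxybenzoate | COC(=O)c1c(O)cc(O)c(Cc2ccc(OCc3ccccc3)cc2)c1CCc1cc(OCc2ccccc2)ccc1Cc1ccc(OCc2ccccc2)cc1 | intermediate
23 | methyl 5-[4-(benzyloxy)benzyl]-6-(2-ArB-ethyl)-2-hydroxy-4-methoxybenzoate | COC(=O)c1c(O)cc(OC)c(Cc2ccc(OCc3ccccc3)cc2)c1CCc1cc(OCc2ccccc2)ccc1Cc1ccc(OCc2ccccc2)cc1 | intermediate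
24 | methyl 2-(benzyloxy)-5-[4-(benzyloxy)benzyl]-6-(2-ArB-ethyl)-4-methoxybenzoate | COC(=O)c1c(OCc2ccccc2)cc(OC)c(Cc2ccc(OCc3ccccc3)cc2)c1CCc1cc(OCc2ccccc2)ccc1Cc1ccc(OCc2ccccc2)cc1 | intermediate
25 | {2-(benzyloxy)-5-[4-(benzyloxy)benzyl]-6-(2-ArB-ethyl)-4-methoxyphenyl}methanol | OCc1c(OCc2ccccc2)cc(OC)c(Cc2ccc(OCc3ccccc3)cc2)c1CCc1cc(OCc2ccccc2)ccc1Cc1ccc(OCc2ccccc2)cc1 | intermediate
26 | 2-(benzyloxy)-5-[4-(benzyloxy)benzyl]-6-(2-ArB-ethyl)-4-methoxybenzaldehyde | O=Cc1c(OCc2ccccc2)cc(OC)c(Cc2ccc(OCc3ccccc3)cc2)c1CCc1cc(OCc2ccccc2)ccc1Cc1ccc(OCc2ccccc2)cc1 | intermediate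
27 | 4-benzyloxybromobenzene | Brc1ccc(OCc2ccccc2)cc1 | starting material
28 | 4-(benzyloxy)phenylmagnesium bromide (not isolated) | Br[Mg]c1ccc(OCc2ccccc2)cc1 | intermediate
29 | [4-(benzyloxy)phenyl]{2-(benzyloxy)-5-[4-(benzyloxy)benzyl]-6-(2-ArB-ethyl)-4-methoxyphenyl}methanol (racemic) | OC(c1ccc(OCc2ccccc2)cc1)c1c(OCc2ccccc2)cc(OC)c(Cc2ccc(OCc3ccccc3)cc2)c1CCc1cc(OCc2ccccc2)ccc1Cc1ccc(OCc2ccccc2)cc1 | intermediate
30 | CNP0147493.0, 2,4-bis(4-hydroxybenzyl)-3-{2-[5-hydroxy-2-(4-hydroxybenzyl)phenyl]ethyl}-5-methoxyphenol (achiral) | COc1cc(O)c(Cc2ccc(O)cc2)c(CCc2cc(O)ccc2Cc2ccc(O)cc2)c1Cc1ccc(O)cc1 | target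

**Step count**
Total steps: 14.
Longest linear sequence: 12 (steps 1–4, then 7–14). Steps 5 and 6 form the short second branch.

**Steps most likely to fail**

Step 7.
- What may go wrong: proton transfer from the enolisable Weinreb amide to the strongly basic dianion, together with slow attack by a secondary carbanion, would return both partners unchanged.
- Fallback: it replaces the Claisen acylation by an aldol addition and an oxidation. It sets out from 11, which iBu2AlH in THF at −78 °C should reduce to 3-{5-(benzyloxy)-2-[4-(benzyloxy)benzyl]phenyl}propanal F1.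
- Dianion 17 adds to this much more electrophilic carbonyl at −78 °C, faster than it can deprotonate it, to give the β-hydroxy keto-dioxinone F2 as a mixture of diastereomers.
- Dess–Martin oxidation of the secondary alcohol brings the route back at 18.

Step 8.
- What may go wrong: retro-Claisen cleavage of the C6-substituted 1,3-diketone by methoxide during the carbonate stage, or pyrone closure of the ketene during thermolysis, would consume the open chain before the aldol occurs.
- Fallback: it forms the same C1–C2 bond without ever freeing the ketene or the triketo ester. It sets out from 18, which is stirred with Et3N in CH2Cl2 at rt.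
- The dioxinone stays intact, its dienolate carbon (future C2) adds to the C1 ketone, and dehydration and enolisation should give the isopropylidene-protected resorcylate 6-[4-(benzyloxy)benzyl]-5-(2-ArB-ethyl)-7-hydroxy-2,2-dimethyl-4H-1,3-benzodioxin-4-one F3.
- The now aromatic and robust lactone-acetal is opened with NaOMe in MeOH, and the route comes back at 22.

Step 14.
- What may go wrong: ionisation of the very electron-rich carbinol, followed by capture by the activated ring B carbon that lies between the bridge and the oxygen (a seven-membered Friedel–Crafts closure). Alternatively, C–OH cleavage may stall on a catalyst crowded by a large polyphenol.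
- Fallback: it avoids the carbinol altogether. It sets out from 25, which methyl chloroformate and pyridine convert into the benzylic methyl carbonate F4.
- A Suzuki–Miyaura coupling of F4 with 4-(benzyloxy)phenylboronic acid under Pd(OAc)2/DPEphos catalysis installs the aryl group directly at the CH2 level and gives the pentabenzyl ether of the target F5.
- Neutral hydrogenolysis over Pd/C then has only O-benzyl bonds to cleave and returns to the route at 30.

**Further compounds**
F1 | step 7 | 3-{5-(benzyloxy)-2-[4-(benzyloxy)benzyl]phenyl}propanal | O=CCCc1cc(OCc2ccccc2)ccc1Cc1ccc(OCc2ccccc2)cc1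
F2 | step 7 | 6-{3-[4-(benzyloxy)benzyl]-4-hydroxy-2-oxo-6-ArB-hexyl}-2,2-dimethyl-4H-1,3-dioxin-4-one (mixture of diastereomers) | CC1(C)OC(=O)C=C(CC(=O)C(Cc2ccc(OCc3ccccc3)cc2)C(O)CCc2cc(OCc3ccccc3)ccc2Cc2ccc(OCc3ccccc3)cc2)O1
F3 | step 8 | 6-[4-(benzyloxy)benzyl]-5-(2-ArB-ethyl)-7-hydroxy-2,2-dimethyl-4H-1,3-benzodioxin-4-one | CC1(C)OC(=O)c2c(CCc3cc(OCc4ccccc4)ccc3Cc3ccc(OCc4ccccc4)cc3)c(Cc3ccc(OCc4ccccc4)cc3)c(O)cc2O1
F4 | step 14 | 2-(benzyloxy)-5-[4-(benzyloxy)benzyl]-6-(2-ArB-ethyl)-4-methoxybenzyl methyl carbonate | COC(=O)OCc1c(OCc2ccccc2)cc(OC)c(Cc2ccc(OCc3ccccc3)cc2)c1CCc1cc(OCc2ccccc2)ccc1Cc1ccc(OCc2ccccc2)cc1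
F5 | step 14 | pentabenzyl ether of the target | COc1cc(OCc2ccccc2)c(Cc2ccc(OCc3ccccc3)cc2)c(CCc2cc(OCc3ccccc3)ccc2Cc2ccc(OCc3ccccc3)cc2)c1Cc1ccc(OCc2ccccc2)cc1
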